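The ratio of isomer of the product to target gained between 20.0 h and 50.0 h, 2.5 percentage points against 6.5 points, was what the meeting on this 3.0 M flask turned on, the elm run being the same flask followed so far.

| flask | substrate | remark | time |
|---|---|---|---|
| elm | 3 M | the very flask that is asked about, followed so far |  |
| flask | 3.0 M |  | 10 d |

- elm (time / h: isomer of the product / %, target / %): 4.00: 0, 2.3; 8.00: 0.4, 4.4; 20.0: 0.7, 9.4; 50.0: 3.2, 15.9

(each reading ± 0.3 percentage points)

1. share of isomer of the product in isomer of the product plus target at 4.0 h
2. share of isomer of the product in isomer of the product plus target at 30 h
3. share of isomer of the product in isomer of the product plus target at 10 d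
4. which of isomer of the product and target there is more of at 10 d

- the analysis behind the earlier runs scatters by 0.3 percentage points, standard deviation

Minutes. The first chemist opened by setting aside the share of the whole and gave 27.8% as the fresh share, the part that isomer of the product takes of what it and target together gain between two readings, a differential selectivity. She warned that this is a reading, each difference carrying the scatter 0.3 points of both its ends, and that the interval before it gave 5.66%. She nevertheless took the late value as standing from then on, reading the late start of the isomer as the filling of an unseen pool that feeds the isomer, which was her judgement and not something the readings prove. On that view the share of the whole, 16.8% at 50.0 h, stands below the fresh share and moves towards it without passing it, so she committed to a share at 10 d a little under 27.8%, with target leading.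

The second chemist made the forecast, 1.5% at 4.0 h, 11% at 30 h and 60% at 10 d, with isomer of the product ahead, holding “so the isomer likely forms from the target”. The two parted at 10 d, and neither gave way.

The flask gives 2.17% at 4.0 h, 12.1% at 30 h and 25.3% at 10 d, with target ahead, 34.1% against 11.6%.

    substrate → target (k = 2.20 × 10⁻⁶ /s)
    substrate ⇌ other conformer (K = 1.60, k = 1.70 × 10⁻⁵ /s)
    other conformer → isomer of the product (k = 4.00 × 10⁻⁷ /s)
    target → over-reaction product (k = 4.80 × 10⁻⁷ /s)
    2 substrate → homo dimer (k = 3.40 × 10⁻⁷ /M/s)

In this flask isomer of the product comes from other conformer, which at 3.20 d falls back to substrate 27 times as fast as it goes on. Target, made 1.59 times as fast as it is used up at 10.0 d, is still gaining there, and the share of the whole, 25.3%, stands under the fresh share of 27.8%. For the neighbour flask with 0.75 M of substrate, the fresh share read at 3 M again puts the share at 10 d a little under 27.8%, with target ahead. That neighbour flask gives 25.2%, with target at 37.1% against isomer of the product at 12.5%.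

All runs stem from a simulated flask with made-up constants; scatter was added.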